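**Strategy**

The dihydrofuran ring is cut at O1–C7a and C3–C3a, the two bonds that join the O1–C2–C3 unit to the adjacent ring A carbons. O1–C2(aryl)=C3 is read as the enolate of an aroylacetate whose ester carbon becomes the CH2OH group, and ring A as a 1-bromo-2-iodoarene with iodine at C3a and bromine at C7a, beside the C7 methoxy group. One copper-catalysed domino C-arylation/O-arylation joins them as a flat benzofuran. This heteroarene is then dearomatised: enantioselective hydrogenation sets C2, epimerisation at C3 gives the trans ring, and reduction, benzylic oxidation and a Wittig reaction at C5 complete balanophonin.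

Key step: step 5

Remark on numbering: atoms are numbered as in benzofuran (O1, C2, C3, C3a, C4 to C7, C7a); ring A is the benzo ring, ring B the pendant 4-hydroxy-3-methoxyphenyl ring. The target as drawn is the trans-(2R,3S) isomer.

Assumption: the facial sense of the Ru–NHC catalyst on 9 cannot be predicted with certainty; whichever ligand antipode delivers the drawn enantiomer in a pilot run is to be used.

**Route**

Step 1
Reactants: 1 acetovanillone, 1-(4-hydroxy-3-methoxyphenyl)ethan-1-one
Product: 2 1-[3-methoxy-4-(methoxymethoxy)phenyl]ethan-1-one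
Conditions: MOMCl, K2CO3, acetone, 0 °C to rt
Reagents that add atoms: chloromethyl methyl ether (COCCl)
Why: Williamson-type O-alkylation of the phenoxide gives the MOM ether, which keeps the phenol out of the copper coupling of step 5 and should survive every basic, reductive and oxidative step up to step 10.

Step 2
Reactants: 2 1-[3-methoxy-4-(methoxymethoxy)phenyl]ethan-1-one
Product: 3 methyl 3-[3-methoxy-4-(methoxymethoxy)phenyl]-3-oxopropanoate
Conditions: NaH, dimethyl carbonate, THF, reflux; then AcOH, H2O, 0 °C
Reagents that add atoms: dimethyl carbonate (COC(=O)OC)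
Why: Crossed Claisen condensation of the methyl ketone enolate with the non-enolisable carbonate is driven by formation of the stabilised β-keto ester enolate.

Step 3
Reactants: 4 methyl 4-amino-3-methoxybenzoate
Product: 5 methyl 4-amino-3-iodo-5-methoxybenzoate
Conditions: N-iodosuccinimide, TFA (cat.), MeCN, rt
Reagents that add atoms: N-iodosuccinimide (O=C1CCC(=O)N1I)
Why: Electrophilic aromatic iodination is steered by the amino group to its only free ortho position, its para position being occupied by the ester.

Step 4
Reactants: 5 methyl 4-amino-3-iodo-5-methoxybenzoate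
Product: 7 methyl 4-bromo-3-iodo-5-methoxybenzoate, via arenediazonium bromide 6 (not isolated)
Conditions: t-BuONO, CuBr2, MeCN, 0 to 60 °C
Reagents that add atoms: copper dibromide, CuBr2 ([Cu+2].[Br-].[Br-])
Why: Sandmeyer bromination under non-aqueous diazotisation replaces the amino group by bromine through an aryl radical that takes bromine from CuBr2, which places Br at the future C7a between iodine and OMe.

Step 5
Reactants: 3 methyl 3-[3-methoxy-4-(methoxymethoxy)phenyl]-3-oxopropanoate; 7 methyl 4-bromo-3-iodo-5-methoxybenzoate
Product: 9 dimethyl 7-methoxy-2-[3-methoxy-4-(methoxymethoxy)phenyl]-1-benzofuran-3,5-dicarboxylate, via bromo keto ester 8 (not isolated)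
Conditions: CuI (10 mol %), K2CO3, THF, 100 °C (sealed vessel)
Reagents that add atoms: none
Why: The potassium enolate of 3 is C-arylated by monovalent copper at the C–I bond of 7 (Ullmann-type Hurtley coupling through an aryl–copper enolate and C–C reductive elimination) to give 8, whose more acidic, chelating enolate then undergoes intramolecular Ullmann O-arylation at the neighbouring C–Br bond. This is the known copper-catalysed domino C-arylation/O-arylation of 1-bromo-2-iodoarenes with β-keto esters to 2,3-disubstituted benzofurans, applied here to an aroylacetate and to a bromide flanked by OMe. The furan ring is closed in the second stage by C–O reductive elimination from a six-membered aryl–copper enolate chelate, formally a 5-exo ipso substitution at C7a, and the aromaticity gained makes the closure irreversible. No stereocentre is formed, since C2 and C3 emerge sp2 and are set in steps 6 and 7. The step needs site selectivity (carbon to C3a, oxygen to C7a), which the reactivity order C–I over C–Br secures, and C- before O-arylation, which the softer enolate carbon secures in the intermolecular stage, while afterwards only oxygen can reach C7a through a five-membered ring. The para ester on ring A activates both carbon–halogen bonds, and the absence of free O–H or N–H groups in 3 and 7 excludes competing heteroatom arylation.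

Step 6
Reactants: 9 dimethyl 7-methoxy-2-[3-methoxy-4-(methoxymethoxy)phenyl]-1-benzofuran-3,5-dicarboxylate
Product: 10 dimethyl (2R,3S)-7-methoxy-2-[3-methoxy-4-(methoxymethoxy)phenyl]-2,3-dihydro-1-benzofuran-3,5-dicarboxylate (cis)
Conditions: Ru(cod)(2-methylallyl)2 (5 mol %), SINpEt·HBF4 [1,3-bis(1-(naphthalen-1-yl)ethyl)-4,5-dihydroimidazolium tetrafluoroborate] (10 mol %, enantiomer chosen for the 2R,3S diester), KOtBu (15 mol %), H2 (100 bar), toluene, 40 °C
Reagents that add atoms: none
Why: Proposed new method: the chiral bis(carbene)ruthenium hydride formed in situ should bind the furan C2=C3 bond of 9, which is the least aromatic and, as a β-aryloxy-β-aryl acrylate, the most polarised π-bond of the molecule, and deliver both hydrogens to one face (syn addition, hence C2 aryl and C3 ester cis), the enantioface being chosen by the two N-(1-naphthylethyl) groups so that C2 becomes R; the closest known reaction types are the enantioselective hydrogenation of 2-arylbenzofurans and of flavones (β-aryloxy enones) with this Ru–NHC system, neither of which has been shown on a fully substituted 2-aryl-3-alkoxycarbonylbenzofuran.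

Step 7
Reactants: 10 dimethyl (2R,3S)-7-methoxy-2-[3-methoxy-4-(methoxymethoxy)phenyl]-2,3-dihydro-1-benzofuran-3,5-dicarboxylate (cis)
Product: 11 dimethyl (2R,3R)-7-methoxy-2-[3-methoxy-4-(methoxymethoxy)phenyl]-2,3-dihydro-1-benzofuran-3,5-dicarboxylate (trans)
Conditions: NaOMe (0.2 equiv), MeOH/THF, 0 °C to rt
Reagents that add atoms: none
Why: Reversible deprotonation α to the C3 ester should equilibrate the cis diester to the thermodynamically preferred trans isomer (C3 inverted, C2 untouched), and methoxide in methanol makes ester exchange degenerate.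

Step 8
Reactants: 11 dimethyl (2R,3R)-7-methoxy-2-[3-methoxy-4-(methoxymethoxy)phenyl]-2,3-dihydro-1-benzofuran-3,5-dicarboxylate (trans)
Product: 12 [(2R,3S)-3-(hydroxymethyl)-7-methoxy-2-[3-methoxy-4-(methoxymethoxy)phenyl]-2,3-dihydro-1-benzofuran-5-yl]methanol
Conditions: LiAlH4, THF, 0 °C; then H2O, aq. NaOH
Reagents that add atoms: none
Why: Hydride reduction turns both methyl esters into primary alcohols without touching the stereocentres, the change of the C3 descriptor being only a change of substituent priority.

Step 9
Reactants: 12 [(2R,3S)-3-(hydroxymethyl)-7-methoxy-2-[3-methoxy-4-(methoxymethoxy)phenyl]-2,3-dihydro-1-benzofuran-5-yl]methanol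
Product: 13 (2R,3S)-3-(hydroxymethyl)-7-methoxy-2-[3-methoxy-4-(methoxymethoxy)phenyl]-2,3-dihydro-1-benzofuran-5-carbaldehyde
Conditions: MnO2 (activated, excess), CH2Cl2, rt
Reagents that add atoms: none
Why: Activated MnO2 oxidises benzylic alcohols chemoselectively, so the ring A CH2OH should become the aldehyde while the non-benzylic CH2OH on C3 is left.

Step 10
Reactants: 13 (2R,3S)-3-(hydroxymethyl)-7-methoxy-2-[3-methoxy-4-(methoxymethoxy)phenyl]-2,3-dihydro-1-benzofuran-5-carbaldehyde
Product: 14 (2R,3S)-2-(4-hydroxy-3-methoxyphenyl)-3-(hydroxymethyl)-7-methoxy-2,3-dihydro-1-benzofuran-5-carbaldehyde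
Conditions: 2 M aq. HCl, THF, rt to 40 °C
Reagents that add atoms: none
Why: Mild acid hydrolysis of the MOM acetal frees the ring B phenol, and any reversible ionisation of the benzylic C2–O1 bond can only re-close to the more stable trans ring because C3 stays fixed.

Step 11
Reactants: 14 (2R,3S)-2-(4-hydroxy-3-methoxyphenyl)-3-(hydroxymethyl)-7-methoxy-2,3-dihydro-1-benzofuran-5-carbaldehyde
Product: 15 balanophonin, (E)-3-[(2R,3S)-2-(4-hydroxy-3-methoxyphenyl)-3-(hydroxymethyl)-7-methoxy-2,3-dihydro-1-benzofuran-5-yl]prop-2-enal
Conditions: Ph3P=CHCHO (1.2 equiv), toluene/THF, 80 °C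
Reagents that add atoms: (triphenylphosphoranylidene)acetaldehyde (O=CC=P(c1ccccc1)(c1ccccc1)c1ccccc1)
Why: Wittig olefination of the aromatic aldehyde with the stabilised formyl ylide should give the (E)-enal directly, and neither the phenol nor the primary alcohol reacts with this weakly basic ylide.

**Compound list**

1 | acetovanillone, 1-(4-hydroxy-3-methoxyphenyl)ethan-1-one | CC(=O)c1ccc(O)c(OC)c1 | starting material
2 | 1-[3-methoxy-4-(methoxymethoxy)phenyl]ethan-1-one | CC(=O)c1ccc(OCOC)c(OC)c1 | intermediate
3 | methyl 3-[3-methoxy-4-(methoxymethoxy)phenyl]-3-oxopropanoate | COC(=O)CC(=O)c1ccc(OCOC)c(OC)c1 | intermediate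
4 | methyl 4-amino-3-methoxybenzoate | COC(=O)c1ccc(N)c(OC)c1 | starting material
5 | methyl 4-amino-3-iodo-5-methoxybenzoate | COC(=O)c1cc(I)c(N)c(OC)c1 | intermediate
6 | 2-iodo-6-methoxy-4-(methoxycarbonyl)benzenediazonium bromide | COC(=O)c1cc(I)c([N+]#N)c(OC)c1.[Br-] | intermediate (not isolated)
7 | methyl 4-bromo-3-iodo-5-methoxybenzoate | COC(=O)c1cc(I)c(Br)c(OC)c1 | intermediate
8 | methyl 4-bromo-3-methoxy-5-{1-methoxy-3-[3-methoxy-4-(methoxymethoxy)phenyl]-1,3-dioxopropan-2-yl}benzoate | COC(=O)c1cc(C(C(=O)OC)C(=O)c2ccc(OCOC)c(OC)c2)c(Br)c(OC)c1 | intermediate (not isolated)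
9 | dimethyl 7-methoxy-2-[3-methoxy-4-(methoxymethoxy)phenyl]-1-benzofuran-3,5-dicarboxylate | COCOc1ccc(-c2oc3c(OC)cc(C(=O)OC)cc3c2C(=O)OC)cc1OC | intermediate
10 | dimethyl (2R,3S)-7-methoxy-2-[3-methoxy-4-(methoxymethoxy)phenyl]-2,3-dihydro-1-benzofuran-3,5-dicarboxylate (cis) | COc1cc([C@@H]2Oc3c(OC)cc(C(=O)OC)cc3[C@@H]2C(=O)OC)ccc1OCOC | intermediate
11 | dimethyl (2R,3R)-7-methoxy-2-[3-methoxy-4-(methoxymethoxy)phenyl]-2,3-dihydro-1-benzofuran-3,5-dicarboxylate (trans) | COc1cc([C@@H]2Oc3c(OC)cc(C(=O)OC)cc3[C@H]2C(=O)OC)ccc1OCOC | intermediate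
12 | [(2R,3S)-3-(hydroxymethyl)-7-methoxy-2-[3-methoxy-4-(methoxymethoxy)phenyl]-2,3-dihydro-1-benzofuran-5-yl]methanol | COc1cc([C@@H]2Oc3c(OC)cc(CO)cc3[C@H]2CO)ccc1OCOC | intermediate
13 | (2R,3S)-3-(hydroxymethyl)-7-methoxy-2-[3-methoxy-4-(methoxymethoxy)phenyl]-2,3-dihydro-1-benzofuran-5-carbaldehyde | COc1cc([C@@H]2Oc3c(OC)cc(C=O)cc3[C@H]2CO)ccc1OCOC | intermediate
14 | (2R,3S)-2-(4-hydroxy-3-methoxyphenyl)-3-(hydroxymethyl)-7-methoxy-2,3-dihydro-1-benzofuran-5-carbaldehyde | COc1cc([C@@H]2Oc3c(OC)cc(C=O)cc3[C@H]2CO)ccc1O | intermediate
15 | balanophonin, (E)-3-[(2R,3S)-2-(4-hydroxy-3-methoxyphenyl)-3-(hydroxymethyl)-7-methoxy-2,3-dihydro-1-benzofuran-5-yl]prop-2-enal | COc1cc([C@@H]2Oc3c(OC)cc(/C=C/C=O)cc3[C@H]2CO)ccc1O | target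

**Step count**

Total: 11 steps. Longest linear sequence: 9 steps (steps 1, 2, 5 to 11; the branch through steps 3 and 4 is equally long).

**Steps most likely to fail**

Step 6 (the only step beyond precedent). The hydrogenation may fail through lack of turnover at the fully substituted C2=C3 bond, through over-reduction of a benzene ring, or through poor enantioface discrimination. The fallback sets out from 9. Dissolving-metal reduction (Mg turnings, MeOH/THF, rt), known for methyl 2-arylbenzofuran-3-carboxylates, should give the trans diester directly as the racemate, because the Mg(OMe)2 formed equilibrates C3. The racemate consists of 11 and its enantiomer dimethyl (2S,3S)-7-methoxy-2-[3-methoxy-4-(methoxymethoxy)phenyl]-2,3-dihydro-1-benzofuran-3,5-dicarboxylate F1. The two are to be separated by preparative HPLC on a chiral stationary phase (cellulose tris(3,5-dimethylphenylcarbamate)). The route is rejoined at 11 and step 7 is no longer needed, at the price of half the material.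

Step 5. The domino may stall at 8 because oxidative addition at the C–Br bond flanked by OMe is slow, or 8 may be lost by retro-Claisen deacylation at 100 °C. The fallback sets out from 3 and 7, separates the two bond formations and hands the ring closure to palladium. CuI/L-proline, K2CO3, DMSO, 40 °C should arylate carbon at the C–I bond only and give 8, now isolated. Pd2(dba)3, DPEphos, Cs2CO3, toluene, 100 °C (intramolecular enolate O-arylation) should then close the furan and return to the route at 9. No compound outside the list is made (F0).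

Step 7. The C3 ester enolate may expel the ring A aryloxide (a β-elimination that opens the ring, helped by the para ester on ring A) faster than it is reprotonated. The fallback sets out from 9 and moves the epimerisation from C3 under base to C2 under acid.
- Hydrogenation as in step 6 but with the other enantiomer of the ligand should give the enantiomeric cis diester dimethyl (2S,3R)-7-methoxy-2-[3-methoxy-4-(methoxymethoxy)phenyl]-2,3-dihydro-1-benzofuran-3,5-dicarboxylate F2, in which C3 already has the spatial arrangement of the target.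
- LiAlH4 (THF, 0 °C) should give the cis diol [(2S,3S)-3-(hydroxymethyl)-7-methoxy-2-[3-methoxy-4-(methoxymethoxy)phenyl]-2,3-dihydro-1-benzofuran-5-yl]methanol F3.
- MnO2 (CH2Cl2, rt) should give the cis aldehyde (2S,3S)-3-(hydroxymethyl)-7-methoxy-2-[3-methoxy-4-(methoxymethoxy)phenyl]-2,3-dihydro-1-benzofuran-5-carbaldehyde F4.
- The acid of step 10 (2 M aq. HCl, THF, 40 °C) should then remove the MOM group and, by reversible ionisation of the benzylic C2–O1 bond to the cation stabilised by the para oxygen of ring B, equilibrate C2 to the more stable trans ring. This rejoins the route at 14.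

**Further compounds**

F1 | step 6 | dimethyl (2S,3S)-7-methoxy-2-[3-methoxy-4-(methoxymethoxy)phenyl]-2,3-dihydro-1-benzofuran-3,5-dicarboxylate (trans, enantiomer of 11) | COc1cc([C@H]2Oc3c(OC)cc(C(=O)OC)cc3[C@@H]2C(=O)OC)ccc1OCOC
F0 | step 5 | none | none
F2 | step 7 | dimethyl (2S,3R)-7-methoxy-2-[3-methoxy-4-(methoxymethoxy)phenyl]-2,3-dihydro-1-benzofuran-3,5-dicarboxylate (cis, enantiomer of 10) | COc1cc([C@H]2Oc3c(OC)cc(C(=O)OC)cc3[C@H]2C(=O)OC)ccc1OCOC
F3 | step 7 | [(2S,3S)-3-(hydroxymethyl)-7-methoxy-2-[3-methoxy-4-(methoxymethoxy)phenyl]-2,3-dihydro-1-benzofuran-5-yl]methanol (cis) | COc1cc([C@H]2Oc3c(OC)cc(CO)cc3[C@H]2CO)ccc1OCOC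
F4 | step 7 | (2S,3S)-3-(hydroxymethyl)-7-methoxy-2-[3-methoxy-4-(methoxymethoxy)phenyl]-2,3-dihydro-1-benzofuran-5-carbaldehyde (cis) | COc1cc([C@H]2Oc3c(OC)cc(C=O)cc3[C@H]2CO)ccc1OCOC
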